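**Assumption:** the SMILES is taken literally, i.e. a cis-fused decalin (5-H syn to the C10 methyl) with configuration (5S,6S,8R,9R,10R,13R).
**Naming:** decalin compounds carry labdane locants (ring A = C1–C5, C10; ring B = C5–C10; C17 = methyl on C8; C18/C19 on C4; C20 on C10; side chain C11–C16). "cis-Decalin" means 5-H syn to C20.

## Retrosynthetic overview

1. Spiro-tetrahydrofuran and lactone are made together in the last step: ring-contractive benzilic-ester-type 1,2-shift (C12 from C16 to C13) in the bis-hemiketal of a 9,15-dihydroxy-13,16-dione.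
2. The dione comes from an alkyne; the alkyne from acetylide opening of a C9 spiro-oxetane; the oxetane by ring expansion of the α-epoxide of the C9 exocyclic alkene (sets C9).
3. Ring A is closed onto ring B by intramolecular tert-alkylation of a silyl enol ether (C4–C5 bond); C6 is then set by thermodynamic reduction.
4. Ring B comes from m-cresol via its p-quinone monoketal and two conjugate additions (methyl, asymmetric, sets C8; then the C1–C4 chain, sets C10).
5. Ring order: B (from the arene), A, oxetane, fused tetrahydropyran/tetrahydrofuran bis-hemiketal, spiro-tetrahydrofuran plus lactone.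

## Route

Step 1
Reactants: 1 3-methylphenol (m-cresol)
Product: 2 4,4-dimethoxy-3-methylcyclohexa-2,5-dien-1-one
Conditions: PhI(OAc)2 (2.2 equiv), MeOH, 0 °C to 20 °C
Reagents that add atoms: methanol, CO
Why: PhI(OAc)2-mediated oxidative dearomatisation of a para-unsubstituted phenol (two two-electron oxidations, each quenched by methanol at the para carbon) gives the p-quinone monoketal whose ketal carbon is the later C9; no stereocentre is formed.

Step 2
Reactants: 2 4,4-dimethoxy-3-methylcyclohexa-2,5-dien-1-one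
Product: 3 (5R)-4,4-dimethoxy-3,5-dimethylcyclohex-2-en-1-one
Conditions: Me2Zn (1.5 equiv), Cu(OTf)2 (2 mol %), O,O′-[(S)-1,1′-binaphthyl-2,2′-diyl] N,N-bis[(R)-1-phenylethyl]phosphoramidite (4 mol %), toluene, −25 °C; aq NH4Cl
Reagents that add atoms: dimethylzinc, C[Zn]C
Why: Feringa-type copper/phosphoramidite-catalysed asymmetric conjugate addition of Me2Zn goes only to the unsubstituted enone, and ligand-controlled face selection sets C8 (5R in 3); the sense is checked on the first run and the ligand antipode used if needed.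

Step 3
Reactants: 4 5-bromo-2-methylpent-2-ene
Product: 5 5-bromo-2-chloro-2-methylpentane
Conditions: HCl (g), CH2Cl2, −20 °C to 0 °C
Reagents that add atoms: hydrogen chloride, Cl
Why: Markovnikov ionic hydrochlorination of the trisubstituted alkene gives the tertiary chloride that later serves as the SN1 electrophile; the primary bromide is untouched and no stereocentre is formed.

Step 4
Reactants: 3 (5R)-4,4-dimethoxy-3,5-dimethylcyclohex-2-en-1-one; 5 5-bromo-2-chloro-2-methylpentane
Product: 7 {[(3R,5R)-3-(4-chloro-4-methylpentyl)-4,4-dimethoxy-3,5-dimethylcyclohex-1-en-1-yl]oxy}trimethylsilane, via Grignard reagent 6 (not isolated)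
Conditions: Mg, THF, 0–20 °C; then CuBr·SMe2 (10 mol %), TMSCl (2 equiv), DMPU, THF, −78 °C to −40 °C; Et3N/pentane work-up
Reagents that add atoms: chlorotrimethylsilane, C[Si](C)(C)Cl
Why: Chlorotrimethylsilane-accelerated copper-catalysed 1,4-addition of the Grignard reagent (Nakamura–Kuwajima conditions): axial attack anti to the C8 methyl (trans-3,5 rule for 5-substituted cyclohexenones) sets the quaternary C10 with the chain trans to C17, and the enolate is trapped regiospecifically toward C5 as the silyl enol ether.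

Step 5
Reactants: 7 {[(3R,5R)-3-(4-chloro-4-methylpentyl)-4,4-dimethoxy-3,5-dimethylcyclohex-1-en-1-yl]oxy}trimethylsilane
Product: 8 (5S,8R,10R)-9,9-dimethoxy-4,4,8,10-tetramethyl-cis-decalin-6-one
Conditions: ZnCl2·OEt2 (0.3 equiv), CH2Cl2, −40 °C to 0 °C
Reagents that add atoms: none
Why: Reetz-type Lewis-acid-mediated intramolecular α-tert-alkylation (SN1) of the silyl enol ether closes ring A (C4–C5): the tertiary cation reaches C5 from the face of the pseudo-axial C1 tether, giving the cis-fused decalin, which is also the thermodynamic fusion because a trans fusion would force C17 and C20 1,3-diaxial; the dimethyl ketal tolerates catalytic ZnCl2.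

Step 6
Reactants: 8 (5S,8R,10R)-9,9-dimethoxy-4,4,8,10-tetramethyl-cis-decalin-6-one
Product: 10 (5S,6S,8R,10R)-6-hydroxy-4,4,8,10-tetramethyl-cis-decalin-9-one, via hydroxy ketal 9 (not isolated)
Conditions: Li, NH3 (l), THF, t-BuOH, −78 °C; NH4Cl; then 2 M HCl, THF, 20 °C
Reagents that add atoms: water, O
Why: Dissolving-metal (Li/NH3) reduction gives the thermodynamically preferred equatorial 6-alcohol (the axial epimer would be 1,3-diaxial to C1), setting C6 cis to 5-H, and aqueous acid then hydrolyses the dimethyl ketal to the C9 ketone with C8 staying in its equatorial, thermodynamic configuration.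

Step 7
Reactants: 10 (5S,6S,8R,10R)-6-hydroxy-4,4,8,10-tetramethyl-cis-decalin-9-one
Product: 11 (5S,6S,8R,10R)-4,4,8,10-tetramethyl-9-methylidene-cis-decalin-6-ol
Conditions: Ph3PCH3Br (4 equiv), KOt-Bu (4 equiv), toluene, 90 °C
Reagents that add atoms: methyltriphenylphosphonium bromide, C[P+](c1ccccc1)(c1ccccc1)c1ccccc1.[Br-]
Why: Wittig methylenation with excess ylide at 90 °C (conditions that work for 2,2,6-trisubstituted cyclohexanones); no new stereocentre, and C8, epimerisable under the basic conditions, stays equatorial.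

Step 8
Reactants: 11 (5S,6S,8R,10R)-4,4,8,10-tetramethyl-9-methylidene-cis-decalin-6-ol
Product: 12 (5S,6S,8R,9R,10R)-4,4,8,10-tetramethyl-cis-decalin-9-spiro-2′-oxiran-6-ol (epoxide O syn to C20)
Conditions: mCPBA, NaHCO3, CH2Cl2, 0 °C
Reagents that add atoms: 3-chloroperoxybenzoic acid, OOC(=O)c1cccc(Cl)c1
Why: Prilezhaev epoxidation: the peracid attacks the exocyclic alkene from the axial face because the equatorial face is blocked by the axial C1 methylene of ring A, so the oxygen ends up syn to C20 and C11 anti, which sets C9.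

Step 9
Reactants: 12 (5S,6S,8R,9R,10R)-4,4,8,10-tetramethyl-cis-decalin-9-spiro-2′-oxiran-6-ol
Product: 13 (5S,6S,8R,9R,10R)-4,4,8,10-tetramethyl-cis-decalin-9-spiro-2′-oxetan-6-ol
Conditions: Me3S(O)I (3 equiv), KOt-Bu (3 equiv), t-BuOH, 50 °C
Reagents that add atoms: trimethylsulfoxonium iodide, C[S+](C)(C)=O.[I-]
Why: Corey–Chaykovsky-type ring expansion of an epoxide to an oxetane with dimethylsulfoxonium methylide (the ylide opens the epoxide at the CH2 terminus, the alkoxide then displaces DMSO in a 4-exo-tet closure); the C9–O bond is never broken, so C9 is retained.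

Step 10
Reactants: 13 (5S,6S,8R,9R,10R)-4,4,8,10-tetramethyl-cis-decalin-9-spiro-2′-oxetan-6-ol; 14 tert-butyl(but-3-yn-1-yloxy)dimethylsilane (TBS-protected but-3-yn-1-ol)
Product: 16 (5S,6S,8R,9R,10R)-9-[6-(tert-butyldimethylsilyloxy)hex-3-yn-1-yl]-4,4,8,10-tetramethyl-cis-decalin-6,9-diol, via lithium acetylide 15 (not isolated)
Conditions: 14 (4 equiv), n-BuLi (4 equiv), THF, −78 °C; BF3·OEt2 (4 equiv); then 13, −78 °C to −40 °C
Reagents that add atoms: none
Why: BF3-promoted SN2 opening of the oxetane by the lithium acetylide at the unsubstituted CH2 (Yamaguchi-type alkynylation) installs C12–C16 and O15 in one step and releases the tertiary 9-OH with C9 untouched; one equivalent of acetylide is consumed by the free 6-OH.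

Step 11
Reactants: 16 (5S,6S,8R,9R,10R)-9-[6-(tert-butyldimethylsilyloxy)hex-3-yn-1-yl]-4,4,8,10-tetramethyl-cis-decalin-6,9-diol
Product: 17 (5S,6S,8R,9R,10R)-9-[6-(tert-butyldimethylsilyloxy)hex-3-yn-1-yl]-9-hydroxy-4,4,8,10-tetramethyl-cis-decalin-6-yl acetate
Conditions: Ac2O, DMAP (cat.), pyridine, 20 °C
Reagents that add atoms: acetic anhydride, CC(=O)OC(C)=O
Why: DMAP-catalysed acetylation esterifies only the secondary equatorial 6-OH; the hindered tertiary 9-OH does not react.

Step 12
Reactants: 17 (5S,6S,8R,9R,10R)-9-[6-(tert-butyldimethylsilyloxy)hex-3-yn-1-yl]-9-hydroxy-4,4,8,10-tetramethyl-cis-decalin-6-yl acetate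
Product: 18 (5S,6S,8R,9R,10R)-9-[6-(tert-butyldimethylsilyloxy)-3,4-dioxohexyl]-9-hydroxy-4,4,8,10-tetramethyl-cis-decalin-6-yl acetate
Conditions: RuCl3·xH2O (3 mol %), NaIO4 (3 equiv), EtOAc/MeCN/H2O, 0 °C
Reagents that add atoms: sodium periodate, [Na+].[O-]I(=O)(=O)=O
Why: Ruthenium tetroxide (RuCl3/NaIO4) oxidation of the internal alkyne gives the 1,2-diketone without touching the acetate, the silyl ether or the tertiary alcohol; no stereocentre changes.

Step 13
Reactants: 18 (5S,6S,8R,9R,10R)-9-[6-(tert-butyldimethylsilyloxy)-3,4-dioxohexyl]-9-hydroxy-4,4,8,10-tetramethyl-cis-decalin-6-yl acetate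
Product: 19 (5S,6S,8R,9R,10R)-9-hydroxy-9-(6-hydroxy-3,4-dioxohexyl)-4,4,8,10-tetramethyl-cis-decalin-6-yl acetate (in equilibrium with its hemiketals)
Conditions: Bu4NF, AcOH (1:1), THF, 0 °C to 20 °C
Reagents that add atoms: none
Why: Fluoride desilylation buffered with acetic acid frees the 15-OH without base-induced benzilic rearrangement or β-elimination.

Step 14
Reactants: 19 (5S,6S,8R,9R,10R)-9-hydroxy-9-(6-hydroxy-3,4-dioxohexyl)-4,4,8,10-tetramethyl-cis-decalin-6-yl acetate
Product: 21 (5S,6S,8R,9R,10R,13R)-6-acetoxy-9,13-epoxylabdan-16,15-olide (CNP0081177.1), via bis-hemiketal 20 (not isolated)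
Conditions: 3,3′-bis(2,4,6-triisopropylphenyl)-1,1′-binaphthyl-2,2′-diyl N-triflylphosphoramide (10 mol %; enantiomer as required for 13R, chosen by a two-flask screen), water-saturated toluene, 40 °C
Reagents that add atoms: none
Why: Proposed new method: the hydroxy-dione closes reversibly to the cis-fused bis-hemiketal 20 (15-OH on the C16 carbonyl, 9-OH on the C13 carbonyl); the chiral acid ionises the C13 lactol to an oxocarbenium ion paired with the chiral anion, and the ring bond C12–C16 then shifts to C13 while the C16 hemiketal collapses to the lactone carbonyl, so the tetrahydropyran contracts to the spiro-tetrahydrofuran and the lactone forms in the same event; ester formation makes this irreversible, so the reversibly formed spiroketal isomer is only a resting state; C9 is retained because its C–O bond is never broken, and C13 is set by the catalyst, which selects between the two rapidly equilibrating diastereomeric bis-hemiketal ion pairs (substrate bias is small because C8 and C10 both present an equatorial methyl to the new ring); closest known chemistry is the benzilic ester rearrangement, acid-catalysed α-ketol/semipinacol shifts, and chiral phosphoric acid-controlled spiroketalisation.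

## Compound list

1 | 3-methylphenol (m-cresol) | Cc1cccc(O)c1 | starting material
2 | 4,4-dimethoxy-3-methylcyclohexa-2,5-dien-1-one | O=C1C=CC(OC)(OC)C(C)=C1 | intermediate
3 | (5R)-4,4-dimethoxy-3,5-dimethylcyclohex-2-en-1-one | O=C1C[C@@H](C)C(OC)(OC)C(C)=C1 | intermediate
4 | 5-bromo-2-methylpent-2-ene | CC(C)=CCCBr | starting material
5 | 5-bromo-2-chloro-2-methylpentane | CC(C)(Cl)CCCBr | intermediate
6 | (4-chloro-4-methylpentyl)magnesium bromide | CC(C)(Cl)CCC[Mg]Br | intermediate
7 | {[(3R,5R)-3-(4-chloro-4-methylpentyl)-4,4-dimethoxy-3,5-dimethylcyclohex-1-en-1-yl]oxy}trimethylsilane | C1=C(O[Si](C)(C)C)C[C@@H](C)C(OC)(OC)[C@]1(C)CCCC(C)(C)Cl | intermediate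
8 | (5S,8R,10R)-9,9-dimethoxy-4,4,8,10-tetramethyl-cis-decalin-6-one | O=C1C[C@@H](C)C(OC)(OC)[C@]2(C)CCCC(C)(C)[C@H]12 | intermediate
9 | (5S,6S,8R,10R)-9,9-dimethoxy-4,4,8,10-tetramethyl-cis-decalin-6-ol | O[C@H]1C[C@@H](C)C(OC)(OC)[C@]2(C)CCCC(C)(C)[C@H]12 | intermediate
10 | (5S,6S,8R,10R)-6-hydroxy-4,4,8,10-tetramethyl-cis-decalin-9-one | O[C@H]1C[C@@H](C)C(=O)[C@]2(C)CCCC(C)(C)[C@H]12 | intermediate
11 | (5S,6S,8R,10R)-4,4,8,10-tetramethyl-9-methylidene-cis-decalin-6-ol | O[C@H]1C[C@@H](C)C(=C)[C@]2(C)CCCC(C)(C)[C@H]12 | intermediate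
12 | (5S,6S,8R,9R,10R)-4,4,8,10-tetramethyl-cis-decalin-9-spiro-2′-oxiran-6-ol | O[C@H]1C[C@@H](C)[C@]2(CO2)[C@]2(C)CCCC(C)(C)[C@H]12 | intermediate
13 | (5S,6S,8R,9R,10R)-4,4,8,10-tetramethyl-cis-decalin-9-spiro-2′-oxetan-6-ol | O[C@H]1C[C@@H](C)[C@]2(CCO2)[C@]2(C)CCCC(C)(C)[C@H]12 | intermediate
14 | tert-butyl(but-3-yn-1-yloxy)dimethylsilane | C#CCCO[Si](C)(C)C(C)(C)C | starting material
15 | lithium 4-(tert-butyldimethylsilyloxy)but-1-yn-1-ide | [Li]C#CCCO[Si](C)(C)C(C)(C)C | intermediate
16 | (5S,6S,8R,9R,10R)-9-[6-(tert-butyldimethylsilyloxy)hex-3-yn-1-yl]-4,4,8,10-tetramethyl-cis-decalin-6,9-diol | O[C@H]1C[C@@H](C)[C@](O)(CCC#CCCO[Si](C)(C)C(C)(C)C)[C@]2(C)CCCC(C)(C)[C@H]12 | intermediate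
17 | (5S,6S,8R,9R,10R)-9-[6-(tert-butyldimethylsilyloxy)hex-3-yn-1-yl]-9-hydroxy-4,4,8,10-tetramethyl-cis-decalin-6-yl acetate | CC(=O)O[C@H]1C[C@@H](C)[C@](O)(CCC#CCCO[Si](C)(C)C(C)(C)C)[C@]2(C)CCCC(C)(C)[C@H]12 | intermediate
18 | (5S,6S,8R,9R,10R)-9-[6-(tert-butyldimethylsilyloxy)-3,4-dioxohexyl]-9-hydroxy-4,4,8,10-tetramethyl-cis-decalin-6-yl acetate | CC(=O)O[C@H]1C[C@@H](C)[C@](O)(CCC(=O)C(=O)CCO[Si](C)(C)C(C)(C)C)[C@]2(C)CCCC(C)(C)[C@H]12 | intermediate
19 | (5S,6S,8R,9R,10R)-9-hydroxy-9-(6-hydroxy-3,4-dioxohexyl)-4,4,8,10-tetramethyl-cis-decalin-6-yl acetate | CC(=O)O[C@H]1C[C@@H](C)[C@](O)(CCC(=O)C(=O)CCO)[C@]2(C)CCCC(C)(C)[C@H]12 | intermediate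
20 | bis-hemiketal of 19: (5S,6S,8R,9R,10R)-6-acetoxy-3a′,7a′-dihydroxy-4,4,8,10-tetramethyl-hexahydrospiro[cis-decalin-9,5′-furo[3,2-b]pyran], cis-fused, both ring-fusion epimers | CC(=O)O[C@H]1C[C@@H](C)[C@]2(CCC3(O)OCCC3(O)O2)[C@]2(C)CCCC(C)(C)[C@H]12 | intermediate
21 | (5S,6S,8R,9R,10R,13R)-6-acetoxy-9,13-epoxylabdan-16,15-olide | CC(=O)O[C@H]1C[C@@H](C)[C@]2(CC[C@]3(CCOC3=O)O2)[C@]2(C)CCCC(C)(C)[C@H]12 | target

## Step count and risk

Total step count: 14. Longest linear sequence: 13 steps (1 to 21 through steps 1, 2 and 4–14; step 3 prepares the side-chain halide).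

**Step 14 (proposed new ring contraction).** It may stall at the spiroketal isomer, lose water from the β-hydroxy ketone, or give poor C13 selectivity. Fallback with known chemistry, setting out from 19 and coming back at 21: KOH in aqueous dioxane effects the classical benzilic acid rearrangement (the acetate is cleaved too) and acidification closes the lactone, giving (5S,6S,8R,9R,10R)-6,9,13-trihydroxylabdan-16,15-olide F6 as a 13-epimer mixture. Acid-catalysed cyclodehydration (TsOH, toluene, 60 °C) through the tertiary C9 cation, captured by the 13-OH from the open face syn to C20, gives after chromatographic removal of the 13-epimer (5S,6S,8R,9R,10R,13R)-6-hydroxy-9,13-epoxylabdan-16,15-olide F7. Acetylation (Ac2O, DMAP, pyridine) then gives 21.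

**Step 4 (quaternary C10 by conjugate addition next to the ketal carbon).** The bulky functionalised Grignard reagent may add too slowly or reduce the γ,γ-dimethoxy enone. Fallback setting out from 3 and coming back at 8 (it also bypasses step 5): CuBr·SMe2-catalysed conjugate addition of allylmagnesium bromide, the least demanding carbon nucleophile, with TBSOTf/Et3N trapping gives tert-butyl{[(3R,5R)-3-allyl-4,4-dimethoxy-3,5-dimethylcyclohex-1-en-1-yl]oxy}dimethylsilane F1. Cross-metathesis with 2-methylbut-3-en-2-ol (second-generation Grubbs catalyst, RuCl2(=CHPh)(PCy3)(H2IMes), CH2Cl2, 40 °C) gives tert-butyl({(3R,5R)-3-[(2E)-4-hydroxy-4-methylpent-2-en-1-yl]-4,4-dimethoxy-3,5-dimethylcyclohex-1-en-1-yl}oxy)dimethylsilane F2. InCl3-catalysed ionisation of the tertiary allylic alcohol and capture of the allyl cation by the silyl enol ether at its tertiary end closes ring A to (5S,8R,10R)-9,9-dimethoxy-4,4,8,10-tetramethyl-cis-decal-2-en-6-one F3. Hydrogenation (H2, Pd/C, EtOAc) gives 8.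

**Step 9 (epoxide-to-oxetane ring expansion at the hindered spiro-epoxide).** The 4-exo closure may lose out to elimination or stop at the ring-opened stage. Fallback setting out from 12 and coming back at 16: lithiated 1-(trimethylsilyl)propyne (n-BuLi, TMEDA, THF, −78 °C to 0 °C) opens the epoxide at C11 to give (5S,6S,8R,9R,10R)-4,4,8,10-tetramethyl-9-[4-(trimethylsilyl)but-3-yn-1-yl]-cis-decalin-6,9-diol F4. K2CO3 in MeOH removes the C-silyl group to give (5S,6S,8R,9R,10R)-9-(but-3-yn-1-yl)-4,4,8,10-tetramethyl-cis-decalin-6,9-diol F5. Its trianion (n-BuLi, 3.3 equiv, THF/DMPU) is alkylated on carbon with tert-butyl(2-iodoethoxy)dimethylsilane to give 16.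

## Further compounds

F1 | step 4 | tert-butyl{[(3R,5R)-3-allyl-4,4-dimethoxy-3,5-dimethylcyclohex-1-en-1-yl]oxy}dimethylsilane | C1=C(O[Si](C)(C)C(C)(C)C)C[C@@H](C)C(OC)(OC)[C@]1(C)CC=C
F2 | step 4 | tert-butyl({(3R,5R)-3-[(2E)-4-hydroxy-4-methylpent-2-en-1-yl]-4,4-dimethoxy-3,5-dimethylcyclohex-1-en-1-yl}oxy)dimethylsilane | C1=C(O[Si](C)(C)C(C)(C)C)C[C@@H](C)C(OC)(OC)[C@]1(C)C/C=C/C(C)(C)O
F3 | step 4 | (5S,8R,10R)-9,9-dimethoxy-4,4,8,10-tetramethyl-cis-decal-2-en-6-one | O=C1C[C@@H](C)C(OC)(OC)[C@]2(C)CC=CC(C)(C)[C@H]12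
F4 | step 9 | (5S,6S,8R,9R,10R)-4,4,8,10-tetramethyl-9-[4-(trimethylsilyl)but-3-yn-1-yl]-cis-decalin-6,9-diol | O[C@H]1C[C@@H](C)[C@](O)(CCC#C[Si](C)(C)C)[C@]2(C)CCCC(C)(C)[C@H]12
F5 | step 9 | (5S,6S,8R,9R,10R)-9-(but-3-yn-1-yl)-4,4,8,10-tetramethyl-cis-decalin-6,9-diol | O[C@H]1C[C@@H](C)[C@](O)(CCC#C)[C@]2(C)CCCC(C)(C)[C@H]12
F6 | step 14 | (5S,6S,8R,9R,10R)-6,9,13-trihydroxylabdan-16,15-olide (13-epimer mixture) | O[C@H]1C[C@@H](C)[C@](O)(CCC2(O)CCOC2=O)[C@]3(C)CCCC(C)(C)[C@H]13
F7 | step 14 | (5S,6S,8R,9R,10R,13R)-6-hydroxy-9,13-epoxylabdan-16,15-olide | O[C@H]1C[C@@H](C)[C@]2(CC[C@]3(CCOC3=O)O2)[C@]2(C)CCCC(C)(C)[C@H]12
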